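Marchantin H is cut at the ethano bridge between the para-disubstituted ring A and the catechol ring C. Both bridge carbons sit para (ring A) or ortho (ring C) to a diaryl ether oxygen. Each is therefore carried as a formyl group that first activates a C–F bond for ether formation by SNAr. It is then united with its twin, a carbon of like polarity, by an intramolecular McMurry coupling. This one operation forms the C–C bond, removes both oxygens and closes the 18-membered ring. Its precursor is the open-chain four-ring dialdehyde 8, whose ring B–ring D ethano bridge is already saturated and flexible. Hydrogenation and demethylation finish the synthesis.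

Key step: step 4

Ring labels:
- Ring A is the para-disubstituted aryloxy ring.
- Ring B is the 1,2,4-trisubstituted ring with one OH.
- Ring C is the tetrasubstituted ring with two OH groups.
- Ring D is the meta-disubstituted ring.

Assumption: the geometry of the alkene formed in step 4 has no consequence, because step 5 saturates it. Compound 9 is written as the E isomer, and any Z isomer would be carried along to the same product.

Step 1
Reactants: 1 5-bromo-2-methoxyphenol; 2 4-fluorobenzaldehyde
Product: 3 4-(5-bromo-2-methoxyphenoxy)benzaldehyde
Conditions: K2CO3, DMF, 130 °C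
Reagents that add atoms: none
Why: SNAr (addition–elimination), in which the para-formyl group stabilises the Meisenheimer adduct so that the phenoxide of 1 displaces fluoride, while the unactivated C–Br bond stays intact.

Step 2
Reactants: 4 3-vinylphenol; 3 4-(5-bromo-2-methoxyphenoxy)benzaldehyde
Product: 6 4-{5-[2-(3-hydroxyphenyl)ethyl]-2-methoxyphenoxy}benzaldehyde, via bis(9-BBN) adduct 5 (not isolated)
Conditions: 4, 9-BBN (2.2 equiv), THF, 0 °C to rt; then aq. K3PO4, 3, Pd(dppf)Cl2 (cat.), DMF, 60 °C
Reagents that add atoms: 9-BBN (9-borabicyclo[3.3.1]nonane), B1C2CCCC1CCC2 (its boron framework stays only in 5; 6 keeps one hydrogen from it)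
Why: 9-BBN adds to the styrene with boron at the terminal carbon (anti-Markovnikov hydroboration, the phenol being masked in passing as its borinate), leftover B–H is destroyed by the aqueous base before aldehyde 3 enters, and the B-alkyl Suzuki–Miyaura coupling then joins the sp3 carbon to the aryl bromide, so the saturated ring B–ring D bridge arises without any hydrogenation in the presence of the aldehyde.

Step 3
Reactants: 6 4-{5-[2-(3-hydroxyphenyl)ethyl]-2-methoxyphenoxy}benzaldehyde; 7 2-fluoro-3,4-dimethoxybenzaldehyde
Product: 8 2-{3-[2-(3-(4-formylphenoxy)-4-methoxyphenyl)ethyl]phenoxy}-3,4-dimethoxybenzaldehyde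
Conditions: Cs2CO3, DMA, 140 °C
Reagents that add atoms: none
Why: SNAr, in which the ortho-formyl group of 7 activates its C–F bond towards the only phenoxide present, and fluoride leaves far more readily than either methoxy group.

Step 4
Reactants: 8 2-{3-[2-(3-(4-formylphenoxy)-4-methoxyphenyl)ethyl]phenoxy}-3,4-dimethoxybenzaldehyde
Product: 9 (E)-didehydro-tri-O-methylmarchantin H (18-membered macrocyclic stilbene, CH=CH between ring A and ring C)
Conditions: TiCl4, Zn dust, pyridine (cat.), THF, reflux; 8 added by syringe pump over about 20 h (final concentration about 1 mM)
Reagents that add atoms: none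
Why: Zn reduces TiCl4 to low-valent titanium, which transfers one electron to each formyl group; the two titanium-bound ketyl radicals combine carbon to carbon, and the surface-bound 1,2-diolate then gives up both oxygens to titanium to leave the stilbene C=C. The closest known reaction type is the intramolecular McMurry coupling of aromatic dialdehydes to macrocyclic stilbenes, a reductive union of two electrophilic carbons. The single ring closed is the 18-membered macrocycle (counted along the shortest path through rings A, B, C and D), formed by end-to-end closure of the open chain with both former carbonyl carbons becoming ring members. No stereocentre arises, and the alkene geometry is irrelevant because step 5 saturates it. The selectivity needed is ring closure over intermolecular coupling, and it is secured by slow addition into a large excess of reagent (pseudo-high dilution) and by the three flexible hinges of 8 (two diaryl ether oxygens and the CH2–CH2 bridge between rings B and D), which let the termini meet without strain. Chemoselectivity is not at stake, since the two aldehydes are the only reducible groups and aryl methyl ethers and diaryl ethers are inert to low-valent titanium.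

Step 5
Reactants: 9 (E)-didehydro-tri-O-methylmarchantin H
Product: 10 tri-O-methylmarchantin H
Conditions: H2 (1 atm), Pd/C (10 wt%), EtOAc–EtOH, rt
Reagents that add atoms: none
Why: Heterogeneous catalytic hydrogenation saturates the stilbene C=C of either geometry, while arenes, methyl ethers and diaryl ethers are untouched under these mild conditions.

Step 6
Reactants: 10 tri-O-methylmarchantin H
Product: 11 marchantin H
Conditions: BBr3 (excess), CH2Cl2, −78 °C to rt; then H2O, work-up under argon
Reagents that add atoms: none
Why: Lewis-acid aryl methyl ether cleavage, in which boron coordinates each methoxy oxygen and bromide attacks the methyl carbon, whereas the diaryl ether C–O bonds offer no sp3 carbon for attack and survive.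

Compound list
1 | 5-bromo-2-methoxyphenol | COc1ccc(Br)cc1O | starting material
2 | 4-fluorobenzaldehyde | O=Cc1ccc(F)cc1 | starting material
3 | 4-(5-bromo-2-methoxyphenoxy)benzaldehyde | COc1ccc(Br)cc1Oc1ccc(C=O)cc1 | intermediate
4 | 3-vinylphenol | C=Cc1cccc(O)c1 | starting material
5 | bis(9-BBN) adduct of 3-vinylphenol (B-alkyl at the terminal carbon, O-boryl at the phenol) | C(Cc1cccc(OB2C3CCCC2CCC3)c1)B1C2CCCC1CCC2 | intermediate
6 | 4-{5-[2-(3-hydroxyphenyl)ethyl]-2-methoxyphenoxy}benzaldehyde | COc1ccc(CCc2cccc(O)c2)cc1Oc1ccc(C=O)cc1 | intermediate
7 | 2-fluoro-3,4-dimethoxybenzaldehyde | COc1ccc(C=O)c(F)c1OC | starting material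
8 | 2-{3-[2-(3-(4-formylphenoxy)-4-methoxyphenyl)ethyl]phenoxy}-3,4-dimethoxybenzaldehyde | COc1ccc(CCc2cccc(Oc3c(C=O)ccc(OC)c3OC)c2)cc1Oc1ccc(C=O)cc1 | intermediate
9 | (E)-didehydro-tri-O-methylmarchantin H (macrocyclic stilbene) | COc1ccc2cc1Oc1ccc(cc1)/C=C/c1ccc(OC)c(OC)c1Oc1cccc(c1)CC2 | intermediate
10 | tri-O-methylmarchantin H | COc1ccc2cc1Oc1ccc(cc1)CCc1ccc(OC)c(OC)c1Oc1cccc(c1)CC2 | intermediate
11 | marchantin H | Oc1ccc2cc1Oc1ccc(cc1)CCc1ccc(O)c(O)c1Oc1cccc(c1)CC2 | target

Total step count: 6. Longest linear sequence: 6 steps (1 → 3 → 6 → 8 → 9 → 10 → 11).

Steps most likely to fail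

Step 4. Intermolecular coupling to oligomers may outrun ring closure, or the reaction may stall at the diolate stage without deoxygenation.
- The fallback sets out from 8 and forms the same bond at the sp3 level.
- NaBH4 in MeOH–THF should reduce both aldehydes to the bis(benzylic alcohol) F1.
- PBr3 in CH2Cl2 at 0 °C should convert it into the bis(benzylic bromide) F2.
- An intramolecular Wurtz-type reductive coupling (Na, tetraphenylethene as electron carrier, THF, high dilution) should close the ring.
- The fallback returns to the route at 10, and step 5 is no longer needed.

Step 2. Boron hydride left in the flask may reduce the aldehyde, or the alkyl group may be lost by β-hydride elimination or protodeboronation before coupling.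
- The fallback sets out from 3 and 4.
- A Heck reaction (Pd(OAc)2, P(o-tol)3, NaOAc, DMA, 120 °C) should give the stilbene 4-{5-[(E)-2-(3-hydroxyphenyl)ethenyl]-2-methoxyphenoxy}benzaldehyde F3.
- Its C=C bond would then be hydrogenated selectively over Pd/C poisoned with diphenyl sulfide (H2, EtOAc, rt), conditions that spare aromatic aldehydes.
- The fallback returns to the route at 6.

Step 3. Addition of the phenoxide to the hindered, electron-rich fluoroarene may be too slow, so the aldehydes degrade at the temperature required.
- The fallback sets out from 6 and replaces addition–elimination by a copper-catalysed Ullmann-type C–O coupling.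
- The coupling partner is purchased 2-bromo-3,4-dimethoxybenzaldehyde F4 (CuI, picolinic acid, K3PO4, DMSO, 90 °C).
- Here the C–Br bond is activated at copper with help from the neighbouring formyl group.
- The fallback returns to the route at 8.

Further compounds
F1 | step 4 | {2-{3-[2-(3-(4-(hydroxymethyl)phenoxy)-4-methoxyphenyl)ethyl]phenoxy}-3,4-dimethoxyphenyl}methanol (bis(benzylic alcohol)) | COc1ccc(CCc2cccc(Oc3c(CO)ccc(OC)c3OC)c2)cc1Oc1ccc(CO)cc1
F2 | step 4 | corresponding bis(benzylic bromide) | COc1ccc(CCc2cccc(Oc3c(CBr)ccc(OC)c3OC)c2)cc1Oc1ccc(CBr)cc1
F3 | step 2 | 4-{5-[(E)-2-(3-hydroxyphenyl)ethenyl]-2-methoxyphenoxy}benzaldehyde | COc1ccc(/C=C/c2cccc(O)c2)cc1Oc1ccc(C=O)cc1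
F4 | step 3 | 2-bromo-3,4-dimethoxybenzaldehyde | COc1ccc(C=O)c(Br)c1OC
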